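Count the target in moles per litre first; percent is then that [target], idle adduct included, over the charge.

| flask | solid substrate | remark | time |
|---|---|---|---|
| alpha | 0.55 M | run made earlier |  |
| blue | 0.30 M |  | 4.0 min |
| ochre | 0.50 M |  | 4.0 min |
| grey | 0.80 M |  | 4.0 min |
| teal | 2.0 M |  | 4.0 min |
| green | 0.25 M |  | 4.0 min |

alpha run (percent of the solid substrate charged)

| time / min | target / % |
|---|---|
| 0.200 | 0 |
| 0.333 | 1.1 |
| 0.667 | 0 |
| 1.33 | 1.2 |
| 2.50 | 10.4 |

(each reading ± 1 percentage point)

- in percentages every species weighs as the solid substrate in it: one idle adduct counts as two
- for target the idle adduct is counted in
- as a solid, counted per litre of solution: solid substrate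
- steps thought possible: starting material -> intermediate A; intermediate A -> intermediate B; intermediate B -> intermediate C; intermediate C -> target; starting material -> decomposition product; starting material + target <-> idle adduct; solid substrate <-> starting material
- at the start none of the solid substrate is in solution
- what has only dissolved of solid substrate counts as not reacted
- in an amount of target, one idle adduct counts as one target

* ranking by amount of target, in percent of the solid substrate charged, from high to low, at 4.0 min (blue / ochre / grey / teal / green)
* the amount of target, in percent of the solid substrate charged of the flask you put first, at 4.0 min
* the amount of target, in percent of the solid substrate charged of the flask you put last, at 4.0 min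

Turn the question round. For teal to stand above green in percent, its [target] must exceed green's 8.00-fold. This ratio of the heavier charge to the lighter, the crossing factor, is what the heavier flask has to beat. The alpha run reads 10.4% at 2.50 min, which is a reading of 0.0572 M of target, but with one charge it can't show how [target] follows the charge. My own reckoning assumes that the solid dissolves only up to a limit per litre. I then estimate the factor teal reaches over green at near 1, less than the crossing factor, which puts teal below green. As an estimate for 2.50 min, the same 0.0572 M would be 22.9% of green's charge and 2.86% of teal's. My reckoning stops there, whereas the forecast goes on to the asked time: green > blue > ochre > grey > teal, with 50% first and 9.5% last, on the ground that “target forms at about the same molarity in every flask while solid remains”.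

The flasks give green > blue > ochre > grey > teal, with 50.8% for green and 8.15% for teal.

    starting material → intermediate A (k = 0.00981 s⁻¹)
    intermediate A → intermediate B (k = 0.0155 s⁻¹)
    intermediate B → intermediate C (k = 0.0903 s⁻¹)
    intermediate C → target (k = 0.0474 s⁻¹)
    starting material → decomposition product (k = 2.18 × 10⁻⁵ s⁻¹)
    starting material + target ⇌ idle adduct, settled at all times (K = 42.7 M⁻¹)
    solid substrate ⇌ starting material, rate k7*(cs7 - [starting material]) while solid is left; crystals form when [starting material] > cs7 (solubility = 0.450 M, k = 0.00715 s⁻¹)

Teal still holds 71.9% of its charge as solid at 4.00 min. Its [target] is 0.163 M against 0.127 M in green, a factor of 1.28 where 8.00 was needed. The neighbour of green charged with 0.42 M needs a factor of 1.68 over green, reaches 1.26 and stands at 38.2%.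

Readings and results are calculated on assumed constants; noise was put on by code.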